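**Plan**
- Locants follow the eudesmane skeleton: C10 is the quaternary carbon with the angular methyl C14, C9 the acyloxy carbon, C7 the side-chain carbon, C5 the ring-fusion CH, C4 the carbinol carbon with methyl C15; β is the face of C14. Retrosynthetic cuts: the C12 oxidation level and the C9 ester first, then C2–C3 together with C4–OH in ring A (one event), then C10–C1 and C5–C4 on the enone of (R)-carvone.
- Forward: ring B is (R)-carvone (its carbonyl becomes C9, its enone carbons C10 and C5, its isopropenyl group sits on C7). An isopropenyl group is added to C5, a propanoate arm to C10, and ring A is closed last.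
- Enabling feature: C4 of ring A is a fully substituted carbinol carbon between C3 and the ring-fusion carbon C5 and 1,3 to the quaternary C10. A C2 radical on the C10 arm can therefore close the C2–C3 bond onto a C5 isopropenyl group (6-endo) and leave a tertiary C4 radical, then cation, that takes up water.
- Stereochemistry: C7 from carvone; C5 by conjugate addition anti to C7; C10 by enolate attack anti to the C5 group (hence the trans ring fusion); C4 by equatorial water capture anti to the axial C14; C9 by equatorial hydride delivery; the side-chain centre from (S)-3-methylpentanoic acid.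
- Endgame: acylation of the C9 alcohol, then allylic oxidation of the C7 isopropenyl group to the acrylic acid.

Key step: step 5

Assumption: (R)-carvone and (S)-3-methylpentanoic acid are taken as purchasable in enantiopure form.

**Step 1**
Reactants: 1 (R)-carvone; 2 isopropenylmagnesium bromide
Product: 4 trimethyl{[(3S,5R)-2-methyl-3,5-di(prop-1-en-2-yl)cyclohex-1-en-1-yl]oxy}silane, via bromomagnesium enolate 3 (not isolated)
Conditions: CuBr·SMe2 (10 mol %), TMSCl, THF, −78 °C; Et3N, pentane work-up
Reagents that add atoms: chlorotrimethylsilane, C[Si](C)(C)Cl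
Why: Copper-catalysed conjugate addition of the Grignard reagent to the enone should deliver the isopropenyl group axially to C5 on the face opposite the C7 isopropenyl group, which sets C5, and TMSCl traps the enolate regiospecifically as the C9=C10 silyl enol ether.

**Step 2**
Reactants: 4 trimethyl{[(3S,5R)-2-methyl-3,5-di(prop-1-en-2-yl)cyclohex-1-en-1-yl]oxy}silane; 5 methyl acrylate
Product: 7 methyl 3-[(1S,4R,6S)-1-methyl-2-oxo-4,6-di(prop-1-en-2-yl)cyclohexyl]propanoate, via lithium enolate 6 (not isolated)
Conditions: MeLi, THF, 0 °C; then 5, −78 °C; AcOH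
Reagents that add atoms: none
Why: MeLi cleaves the silyl enol ether to the regiodefined lithium enolate, whose Michael addition to methyl acrylate should occur at C10 on the face opposite the C5 isopropenyl group (held pseudoaxial by allylic 1,2-strain with the C10 methyl), which sets the quaternary C10 with its new arm trans to the C5 group.

**Step 3**
Reactants: 7 methyl 3-[(1S,4R,6S)-1-methyl-2-oxo-4,6-di(prop-1-en-2-yl)cyclohexyl]propanoate
Product: 8 3-[(1S,4R,6S)-1-methyl-2-oxo-4,6-di(prop-1-en-2-yl)cyclohexyl]propanoic acid
Conditions: LiOH, THF/H2O, 0 °C to rt; then 1 M HCl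
Reagents that add atoms: lithium hydroxide, [Li+].[OH-]
Why: Saponification of the methyl ester should be clean because C10 is quaternary and neither C5 nor C7 is α to the ketone, so no stereocenter can epimerise.

**Step 4**
Reactants: 8 3-[(1S,4R,6S)-1-methyl-2-oxo-4,6-di(prop-1-en-2-yl)cyclohexyl]propanoic acid
Product: 9 1,3-dioxoisoindolin-2-yl 3-[(1S,4R,6S)-1-methyl-2-oxo-4,6-di(prop-1-en-2-yl)cyclohexyl]propanoate
Conditions: N-hydroxyphthalimide, N,N'-diisopropylcarbodiimide, DMAP (cat.), CH2Cl2, rt
Reagents that add atoms: N-hydroxyphthalimide, O=C1c2ccccc2C(=O)N1O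
Why: Carbodiimide coupling (Steglich-type esterification) should turn the acid into the redox-active N-acyloxyphthalimide that the single-electron reduction in step 5 needs.

**Step 5**
Reactants: 9 1,3-dioxoisoindolin-2-yl 3-[(1S,4R,6S)-1-methyl-2-oxo-4,6-di(prop-1-en-2-yl)cyclohexyl]propanoate
Product: 10 (4R,5R,7R,10S)-4-hydroxyeudesm-11-en-9-one
Conditions: fac-Ir(ppy)3 (ppy = 2-phenylpyridinato, 2 mol %), acetone/H2O (9:1), blue LEDs (450 nm), rt, degassed (Ar)
Reagents that add atoms: water, O
Why: Proposed new method: the excited trivalent iridium photocatalyst should reduce the N-acyloxyphthalimide, which fragments to phthalimide anion, CO2 and the primary C2 radical; this radical adds to the terminal carbon (C3) of the C5 isopropenyl group, the tertiary C4 radical is oxidised by the tetravalent iridium species to the C4 cation, and water captures it while the phthalimide anion takes up the proton, so the cycle is redox-neutral. The closest known reaction types are the photoredox decarboxylative oxyalkylation of styrenes with N-acyloxyphthalimides (radical-polar crossover) and the endo-selective cyclisation of 5-substituted hex-5-enyl radicals; new is their union on an unactivated 1,1-disubstituted alkene. Ring A closes in the 6-endo-trig mode, which should win over 5-exo because exo attack would have to build a quaternary C4 between C5 and the quaternary C10 and end in a primary radical, whereas endo attack gives a tertiary radical in a strain-free trans-decalin. The ring fusion needs no control here, since C5 and C10 already carry their arms trans on ring B; the only new stereocenter, C4, is controlled by the axial C14 methyl on C10, which is 1,3-diaxial to the β face of C4 and should steer water to the equatorial α face (hydroxyl equatorial, C15 axial). The step needs chemoselective radical formation (only the activated ester is reduced, the ketone and both alkenes are not), site selectivity between the two isopropenyl groups (only the C5 group is within reach of a six-membered transition state, the C7 group would require a bridged ring) and water capture in competition with proton loss from the cation, for which the water-rich, neutral medium is chosen.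

**Step 6**
Reactants: 10 (4R,5R,7R,10S)-4-hydroxyeudesm-11-en-9-one
Product: 11 (4R,5R,7R,9R,10S)-eudesm-11-ene-4,9-diol
Conditions: LiBH(s-Bu)3, THF, −78 to 0 °C; then H2O
Reagents that add atoms: none
Why: In this diastereoselective ketone reduction with a bulky trialkylborohydride, axial approach to C9 is blocked on the α face by the axial C7 isopropenyl group (1,3-diaxial), so hydride should arrive equatorially from the β face and give the axial 9α-alcohol, which sets C9.

**Step 7**
Reactants: 12 (S)-3-methylpentanoic acid
Product: 13 (S)-3-methylpentanoyl chloride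
Conditions: (COCl)2, DMF (cat.), CH2Cl2, 0 °C to rt
Reagents that add atoms: oxalyl chloride, O=C(Cl)C(=O)Cl
Why: Acid chloride formation with oxalyl chloride under DMF catalysis is standard, and the β-stereocenter cannot epimerise.

**Step 8**
Reactants: 11 (4R,5R,7R,9R,10S)-eudesm-11-ene-4,9-diol; 13 (S)-3-methylpentanoyl chloride
Product: 14 (4R,5R,7R,9R,10S)-4-hydroxyeudesm-11-en-9-yl (3S)-3-methylpentanoate
Conditions: pyridine, DMAP (cat.), CH2Cl2, 0 to 40 °C
Reagents that add atoms: none
Why: DMAP-catalysed acylation should esterify the secondary C9 alcohol while the tertiary C4 alcohol, which is acylated far more slowly under these conditions, stays free, and no stereocenter is touched.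

**Step 9**
Reactants: 14 (4R,5R,7R,9R,10S)-4-hydroxyeudesm-11-en-9-yl (3S)-3-methylpentanoate
Product: 15 (4R,5R,7R,9R,10S)-4,12-dihydroxyeudesm-11(13)-en-9-yl (3S)-3-methylpentanoate
Conditions: SeO2 (0.3 equiv), t-BuOOH, CH2Cl2, rt
Reagents that add atoms: tert-butyl hydroperoxide, CC(C)(C)OO (oxygen passed on by SeO2, O=[Se]=O)
Why: SeO2 allylic oxidation (Riley oxidation: ene reaction, then 2,3-sigmatropic shift, with reoxidation by the hydroperoxide) should hydroxylate the methyl group of the 1,1-disubstituted isopropenyl unit in preference to the ring methine C7.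

**Step 10**
Reactants: 15 (4R,5R,7R,9R,10S)-4,12-dihydroxyeudesm-11(13)-en-9-yl (3S)-3-methylpentanoate
Product: 16 (4R,5R,7R,9R,10S)-4-hydroxy-12-oxoeudesm-11(13)-en-9-yl (3S)-3-methylpentanoate
Conditions: TEMPO (10 mol %), PhI(OAc)2, CH2Cl2, rt
Reagents that add atoms: none
Why: Oxoammonium-mediated (TEMPO) oxidation should take the primary allylic alcohol to the enal and leave the tertiary alcohol, the ester and the alkene untouched, and any enal already formed in step 9 converges here.

**Step 11**
Reactants: 16 (4R,5R,7R,9R,10S)-4-hydroxy-12-oxoeudesm-11(13)-en-9-yl (3S)-3-methylpentanoate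
Product: 17 (4R,5R,7R,9R,10S)-4-hydroxy-9-[(3S)-3-methylpentanoyloxy]eudesm-11(13)-en-12-oic acid (target)
Conditions: NaClO2, NaH2PO4, 2-methyl-2-butene, t-BuOH/H2O, rt
Reagents that add atoms: sodium chlorite, [Na+].[O-]Cl=O
Why: Pinnick oxidation should convert the α-methylene aldehyde into the acrylic acid without touching the alkene (hypochlorous acid is scavenged by 2-methyl-2-butene), the ester or the tertiary alcohol.

**Compound list**
1 | (R)-carvone, (5R)-2-methyl-5-(prop-1-en-2-yl)cyclohex-2-en-1-one | CC(=C)[C@@H]1CC=C(C)C(=O)C1 | starting material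
2 | isopropenylmagnesium bromide | CC(=C)[Mg]Br | starting material
3 | bromomagnesium (3S,5R)-2-methyl-3,5-di(prop-1-en-2-yl)cyclohex-1-en-1-olate | CC(=C)[C@@H]1C[C@@H](C(C)=C)C(C)=C(O[Mg]Br)C1 | intermediate
4 | trimethyl{[(3S,5R)-2-methyl-3,5-di(prop-1-en-2-yl)cyclohex-1-en-1-yl]oxy}silane | CC(=C)[C@@H]1C[C@@H](C(C)=C)C(C)=C(O[Si](C)(C)C)C1 | intermediate
5 | methyl acrylate | C=CC(=O)OC | starting material
6 | lithium (3S,5R)-2-methyl-3,5-di(prop-1-en-2-yl)cyclohex-1-en-1-olate | CC(=C)[C@@H]1C[C@@H](C(C)=C)C(C)=C(O[Li])C1 | intermediate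
7 | methyl 3-[(1S,4R,6S)-1-methyl-2-oxo-4,6-di(prop-1-en-2-yl)cyclohexyl]propanoate | CC(=C)[C@@H]1C[C@@H](C(C)=C)[C@](C)(CCC(=O)OC)C(=O)C1 | intermediate
8 | 3-[(1S,4R,6S)-1-methyl-2-oxo-4,6-di(prop-1-en-2-yl)cyclohexyl]propanoic acid | CC(=C)[C@@H]1C[C@@H](C(C)=C)[C@](C)(CCC(=O)O)C(=O)C1 | intermediate
9 | 1,3-dioxoisoindolin-2-yl 3-[(1S,4R,6S)-1-methyl-2-oxo-4,6-di(prop-1-en-2-yl)cyclohexyl]propanoate | CC(=C)[C@@H]1C[C@@H](C(C)=C)[C@](C)(CCC(=O)ON2C(=O)c3ccccc3C2=O)C(=O)C1 | intermediate
10 | (4R,5R,7R,10S)-4-hydroxyeudesm-11-en-9-one (trans-decalin; 4α-OH, 5α-H, 7α-isopropenyl, 10β-CH3) | CC(=C)[C@@H]1C[C@@H]2[C@](C)(CCC[C@@]2(C)O)C(=O)C1 | intermediate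
11 | (4R,5R,7R,9R,10S)-eudesm-11-ene-4,9-diol (9α-OH) | CC(=C)[C@@H]1C[C@@H]2[C@](C)(CCC[C@@]2(C)O)[C@H](O)C1 | intermediate
12 | (S)-3-methylpentanoic acid | CC[C@H](C)CC(=O)O | starting material
13 | (S)-3-methylpentanoyl chloride | CC[C@H](C)CC(=O)Cl | intermediate
14 | (4R,5R,7R,9R,10S)-4-hydroxyeudesm-11-en-9-yl (3S)-3-methylpentanoate | CC(=C)[C@@H]1C[C@@H]2[C@](C)(CCC[C@@]2(C)O)[C@H](OC(=O)C[C@@H](C)CC)C1 | intermediate
15 | (4R,5R,7R,9R,10S)-4,12-dihydroxyeudesm-11(13)-en-9-yl (3S)-3-methylpentanoate | OCC(=C)[C@@H]1C[C@@H]2[C@](C)(CCC[C@@]2(C)O)[C@H](OC(=O)C[C@@H](C)CC)C1 | intermediate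
16 | (4R,5R,7R,9R,10S)-4-hydroxy-12-oxoeudesm-11(13)-en-9-yl (3S)-3-methylpentanoate | O=CC(=C)[C@@H]1C[C@@H]2[C@](C)(CCC[C@@]2(C)O)[C@H](OC(=O)C[C@@H](C)CC)C1 | intermediate
17 | (4R,5R,7R,9R,10S)-4-hydroxy-9-[(3S)-3-methylpentanoyloxy]eudesm-11(13)-en-12-oic acid | C=C(C(=O)O)[C@@H]1C[C@@H]2[C@](C)(CCC[C@@]2(C)O)[C@H](OC(=O)C[C@@H](C)CC)C1 | target

**Step count and risks**
Total step count: 11. Longest linear sequence: 10 steps (steps 1 to 6 and 8 to 11, from (R)-carvone).

Steps most likely to fail:

Step 5 (Proposed new method). What may go wrong: ring closure in the exo mode, loss of a proton from the C4 cation in place of water capture, or quenching of the open-chain radical before it cyclises. The fallback uses known chemistry, sets out from 4 and comes back at 11. Lithium enolate 6, regenerated from 4 with MeLi, is alkylated with but-3-en-1-yl trifluoromethanesulfonate (THF, −78 °C), with the same facial course as in step 2, to give (2S,3S,5R)-2-(but-3-en-1-yl)-2-methyl-3,5-di(prop-1-en-2-yl)cyclohexan-1-one F1. Ring-closing metathesis between the butenyl terminus and the C5 isopropenyl group (second-generation Grubbs catalyst RuCl2(=CHPh)(PCy3)(H2IMes), CH2Cl2, 40 °C) should close ring A as the trisubstituted cyclohexene (5S,7R,10S)-eudesma-3,11-dien-9-one F2. Epoxidation with mCPBA (NaHCO3, CH2Cl2, 0 °C) should take the electron-richer trisubstituted ring alkene in preference to the 1,1-disubstituted C7 isopropenyl group, from the α face away from C14, and give (3R,4S,5R,7R,10S)-3,4-epoxyeudesm-11-en-9-one F3. LiEt3BH (THF, 0 °C) should then open the epoxide at the secondary carbon C3 and reduce the C9 ketone from the equatorial side in the same flask, which leads to diol 11.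

Step 2. What may go wrong: anionic oligomerisation of the acrylate by the ester enolate that forms, or proton transfer in place of addition at the hindered enolate carbon. The fallback sets out from 4 and comes back at 8. Enolate 6 is alkylated with allyl iodide (THF, −78 to 0 °C) to give (2S,3S,5R)-2-allyl-2-methyl-3,5-di(prop-1-en-2-yl)cyclohexan-1-one F4. Hydroboration of the monosubstituted alkene with disiamylborane, which discriminates against the two 1,1-disubstituted alkenes, followed by NaOH/H2O2 should give (2S,3S,5R)-2-(3-hydroxypropyl)-2-methyl-3,5-di(prop-1-en-2-yl)cyclohexan-1-one F5. Oxidation of the primary alcohol with TEMPO and PhI(OAc)2 in MeCN/H2O then gives acid 8.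

Step 6. What may go wrong: poor facial selectivity of hydride delivery, or no reduction at the carbonyl next to the quaternary carbon. The fallback sets out from 10 and comes back at 14. Dissolving-metal reduction (Li, liquid NH3, THF, −78 °C; NH4Cl) should give the thermodynamically preferred equatorial alcohol (4R,5R,7R,9S,10S)-eudesm-11-ene-4,9-diol F6. Mitsunobu esterification with acid 12 (PPh3, diisopropyl azodicarboxylate, toluene) should invert C9 and give ester 14 directly, while the tertiary alcohol does not react.

**Further compounds**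
F1 | step 5 | (2S,3S,5R)-2-(but-3-en-1-yl)-2-methyl-3,5-di(prop-1-en-2-yl)cyclohexan-1-one | CC(=C)[C@@H]1C[C@@H](C(C)=C)[C@](C)(CCC=C)C(=O)C1
F2 | step 5 | (5S,7R,10S)-eudesma-3,11-dien-9-one | CC(=C)[C@@H]1C[C@@H]2[C@](C)(CCC=C2C)C(=O)C1
F3 | step 5 | (3R,4S,5R,7R,10S)-3,4-epoxyeudesm-11-en-9-one | CC(=C)[C@@H]1C[C@@H]2[C@](C)(CC[C@H]3O[C@@]23C)C(=O)C1
F4 | step 2 | (2S,3S,5R)-2-allyl-2-methyl-3,5-di(prop-1-en-2-yl)cyclohexan-1-one | CC(=C)[C@@H]1C[C@@H](C(C)=C)[C@](C)(CC=C)C(=O)C1
F5 | step 2 | (2S,3S,5R)-2-(3-hydroxypropyl)-2-methyl-3,5-di(prop-1-en-2-yl)cyclohexan-1-one | CC(=C)[C@@H]1C[C@@H](C(C)=C)[C@](C)(CCCO)C(=O)C1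
F6 | step 6 | (4R,5R,7R,9S,10S)-eudesm-11-ene-4,9-diol | CC(=C)[C@@H]1C[C@@H]2[C@](C)(CCC[C@@]2(C)O)[C@@H](O)C1
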